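(Readings and results were computed from invented constants; the scatter is artificial.)

Your vessel is closed, stirred and held at one temperature, and in it starting material and reagent combine to target, with free catalyst as catalyst. These are the charges, the earlier readings and what is asked.

| flask | starting material | reagent | free catalyst | time |
|---|---|---|---|---|
| theta | 0.800 M | 0.640 M | 0.0640 M |  |
| zeta | 0.320 M | 0.160 M | 0.0640 M |  |
| beta | 1.60 M | 0.640 M | 0.0640 M |  |
| epsilon | 0.800 M | 0.640 M | 0.130 M |  |
| alpha | 0.800 M | 0.640 M | 0.0640 M | 180 h |

- theta run (time / h: [starting material] / M): 1.8: 0.640; 2.8: 0.601; 4.4: 0.567; 7.0: 0.486; 11: 0.384; 18: 0.286; 28: 0.225; 44: 0.170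
- zeta run (time / h: [starting material] / M): 1.8: 0.293; 2.8: 0.303; 4.4: 0.306; 7.0: 0.312; 11: 0.299; 18: 0.289; 28: 0.292; 44: 0.281
- beta run (time / h: [starting material] / M): 1.8: 1.272; 2.8: 1.199; 4.4: 1.122; 7.0: 1.017; 11: 0.978; 18: 0.954; 28: 0.967; 44: 0.948
- epsilon run (time / h: [starting material] / M): 1.8: 0.555; 2.8: 0.510; 4.4: 0.455; 7.0: 0.403; 11: 0.311; 18: 0.249; 28: 0.206; 44: 0.172

(standard deviation of a reading: 0.008 M)

* reaction order in [free catalyst] at the outset, round the charge of the theta run, defined at two percent of the starting material turned into target
* reaction order in [reagent] at the outset, round the charge of the theta run, defined at two percent of the starting material turned into target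
* the zeta run starts with 0.480 M less of starting material and of reagent than the theta run, and with no target. Compared where both hold the same amount of starting material, once fifteen percent of what the zeta run was charged with has turned into target, is the zeta run faster, slower or alike (within a tenth)?
* starting material in the alpha run at 180 h, as a share of the starting material charged

- Overall: starting material + reagent -> target, with free catalyst as catalyst.
- Constant volume, constant temperature.
- "The second partner" is reagent.
- An order is taken over about fifteen percent of the charge, up and down.

Watch the first reading, at 1.8 h, for a pair of results that seem not to go together. The beta run, charged with twice the starting material of the theta run, has lost 0.328 M against 0.160 M in the theta run, and that loss is twice as large too. The epsilon run, charged with twice the free catalyst of the theta run, has lost 0.245 M, which is 1.53 times the theta loss, less than the rise in the charge. So a catalyst that turns the reaction over does not seem to pay in proportion.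

Go to logarithms to put a figure on this. Between the theta and epsilon runs the charge of free catalyst rises by 0.308 in powers of ten, and the early loss rises by 0.185. Their quotient is my own reckoning of the log-ratio order n_C, the powers of ten gained in early loss for each power of ten gained in charge: 0.601. The same reckoning for starting material, between the theta and beta runs, gives 1.04. So the early loss reads at about one power in starting material and at less in free catalyst. These are readings, each loss carrying a scatter of 0.008 M, and they lie later than the point asked about, but I would commit to about 0.601 for the order in free catalyst.

The forecast gives 1.2 for free catalyst, 1.2 for reagent, slower for the zeta run and 20% for the alpha run. Its ground for the orders is that “part of the catalyst has already been lost”. On free catalyst it stands above my reckoning.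

The flask gives 0.74 for free catalyst, 1.1 for reagent, slower for the zeta run and 20.0% for the alpha run.

    2 free catalyst ⇌ catalyst dimer, settled at all times (14.80 /M)
    free catalyst + starting material + reagent → target + free catalyst (12.28 /M²/h)
    free catalyst → spent catalyst (2.596 /h)
    starting material + reagent + target → 2 target (0.5796 /M²/h)

Carried forward, n_C of 0.601 turns the charge of the epsilon run into a rate 1.53 times that of the theta run, and the simulated ratio at the same amount of target is 1.6. Now watch the zeta run against the theta run at the point the question names, where both hold the same amount of starting material: the zeta rate is 0.091 of the theta rate. The step of free catalyst to spent catalyst widens that gap, for without it the ratio in the zeta run is 0.61.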